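**Assumptions (one line each).** Boronic acid 8 is bought as a catalogue reagent. The (S)-biaryl bisphosphine is assumed to give the (2S) product, by analogy with (S)-BINAP giving (S)-3-arylcyclohexanones; if the first run gives (2R), use the (R)-ligand. The route has not been run; yields and selectivities are expectations.

## Retrosynthetic overview

- Target ⇒ global MOM/TBS removal from the fully protected (2S)-flavanone.
- Key disconnection C2–C1′: the protected flavanone ⇒ a 5,7-bis(MOM-oxy)-6,8-diprenylchromone plus an intact 3,5-dioxygenated arylboronic acid. In the forward direction this is a Rh-catalysed enantioselective 1,4-arylation that dearomatises the γ-pyrone ring and sets C2.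
- Chromone ⇒ one-carbon annulation (DMF-DMA) of the mirror-symmetric 3,5-diprenyl-phloracetophenone bis-MOM ether; the symmetry means either ortho oxygen gives the same ring.
- Diprenyl ketone ⇒ 2,4,6-trihydroxyacetophenone plus two prenyl bromide (C-prenylation).
- Ring order: A ring bought (aromatic feedstock); B ring bought (boronic acid); C ring built as an aromatic pyrone, then dearomatised in the stereo-defining step.

## Route

**Step 1**
Reactants: 1, 2,4,6-trihydroxyacetophenone (phloracetophenone); 2, prenyl bromide (1-bromo-3-methylbut-2-ene)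
Product: 3, 1-[2,4,6-trihydroxy-3,5-bis(3-methylbut-2-en-1-yl)phenyl]ethan-1-one
Conditions: 2 (2.1 equiv), 10% aq KOH, 0 °C → rt; then 1 M HCl, SiO2 chromatography
Reagents that add atoms: prenyl bromide, CC(C)=CCBr (two equivalents incorporated)
Why: Phenolate C-alkylation of the acylphloroglucinol (the deoxyhumulone-type diprenylation); water favours C- over O-alkylation, and the two free ring CH positions are alkylated via cyclohexadienone tautomers that re-aromatise; a modest yield (about 30–40%) is expected because mono-, gem-di- and tri-prenylated by-products form.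

**Step 2**
Reactants: 3; 4, chloromethyl methyl ether (MOMCl)
Product: 5, 1-[2-hydroxy-4,6-bis(methoxymethoxy)-3,5-bis(3-methylbut-2-en-1-yl)phenyl]ethan-1-one
Conditions: MOMCl (2.3 equiv), i-Pr2NEt (3 equiv), CH2Cl2, 0 °C → rt
Reagents that add atoms: MOMCl, COCCl (two equivalents incorporated)
Why: Williamson-type acetalisation of phenols; the 4-OH and one ortho OH react, while the remaining ortho OH is deactivated by its hydrogen bond to the acetyl group, and the symmetry of 3 makes the product unique.

**Step 3**
Reactants: 5; 6, N,N-dimethylformamide dimethyl acetal (DMF-DMA)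
Product: 7, 5,7-bis(methoxymethoxy)-6,8-bis(3-methylbut-2-en-1-yl)-4H-chromen-4-one
Conditions: DMF-DMA (3 equiv), PhMe, 100 °C; concentrate; then SiO2, CH2Cl2, rt → 40 °C
Reagents that add atoms: DMF-DMA, COC(OC)N(C)C (supplies the C2 carbon)
Why: Enaminone formation at the acetyl CH3, then silica-promoted 6-endo addition of the free phenol and loss of Me2NH (enaminone route to chromones); the non-acidic closure keeps the MOM and prenyl groups intact.

**Step 4 (key step)**
Reactants: 7; 8, [3,5-bis(tert-butyldimethylsilyloxy)phenyl]boronic acid
Product: 9, (2S)-2-[3,5-bis(tert-butyldimethylsilyloxy)phenyl]-5,7-bis(methoxymethoxy)-6,8-bis(3-methylbut-2-en-1-yl)-2,3-dihydro-4H-chromen-4-one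
Conditions: 8 (2.5 equiv), [RhCl(C2H4)2]2 (2.5 mol %), (S)-MeO-F12-BIPHEP (5.5 mol %), aq KOH (10 mol %), PhMe/H2O (10:1), 30–40 °C
Reagents that add atoms: boronic acid 8, CC(C)(C)[Si](C)(C)Oc1cc(cc(O[Si](C)(C)C(C)(C)C)c1)B(O)O (aryl group transferred)
Why: Hayashi–Miyaura Rh(I)-catalysed asymmetric 1,4-addition: the aryl–Rh species adds across C2=C3 of the γ-pyrone from the C2 Re face selected by the (S)-bisphosphine and water protonates the Rh enolate, dearomatising the pyrone and setting (2S); the electron-poor ligand is chosen because this chromone is a weak, electron-rich acceptor, and the prenyl alkenes, MOM and aryl-OTBS groups are inert under these near-neutral conditions.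

**Step 5**
Reactants: 9
Product: 10, (2S)-2-(3,5-dihydroxyphenyl)-5,7-dihydroxy-6,8-bis(3-methylbut-2-en-1-yl)-2,3-dihydro-4H-chromen-4-one (target, CID26213315)
Conditions: 3 M aq HCl/MeOH/THF (1:3:1), 40 °C, monitored to completion
Reagents that add atoms: none
Why: Acid-catalysed acetal methanolysis (MOM) and acidic solvolysis of the aryl silyl ethers in one operation; C2 is not scrambled because no base is present (no retro-oxa-Michael opening) and the meta-dioxygenated B ring cannot stabilise a benzylic cation or quinone methide.

## Compound list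

1 | 2,4,6-trihydroxyacetophenone | CC(=O)c1c(O)cc(O)cc1O | starting material
2 | prenyl bromide | CC(C)=CCBr | starting material
3 | 1-[2,4,6-trihydroxy-3,5-bis(3-methylbut-2-en-1-yl)phenyl]ethan-1-one | CC(=O)c1c(O)c(CC=C(C)C)c(O)c(CC=C(C)C)c1O | intermediate
4 | chloromethyl methyl ether | COCCl | starting material
5 | 1-[2-hydroxy-4,6-bis(methoxymethoxy)-3,5-bis(3-methylbut-2-en-1-yl)phenyl]ethan-1-one | CC(=O)c1c(O)c(CC=C(C)C)c(OCOC)c(CC=C(C)C)c1OCOC | intermediate
6 | N,N-dimethylformamide dimethyl acetal | COC(OC)N(C)C | starting material
7 | 5,7-bis(methoxymethoxy)-6,8-bis(3-methylbut-2-en-1-yl)-4H-chromen-4-one | O=c1ccoc2c(CC=C(C)C)c(OCOC)c(CC=C(C)C)c(OCOC)c12 | intermediate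
8 | [3,5-bis(tert-butyldimethylsilyloxy)phenyl]boronic acid | CC(C)(C)[Si](C)(C)Oc1cc(cc(O[Si](C)(C)C(C)(C)C)c1)B(O)O | starting material
9 | (2S)-2-[3,5-bis(TBSO)phenyl]-5,7-bis(MOM-oxy)-6,8-diprenylchroman-4-one | CC(C)=CCc1c(OCOC)c(CC=C(C)C)c2c(c1OCOC)C(=O)C[C@@H](c1cc(O[Si](C)(C)C(C)(C)C)cc(O[Si](C)(C)C(C)(C)C)c1)O2 | intermediate
10 | (2S)-2-(3,5-dihydroxyphenyl)-5,7-dihydroxy-6,8-diprenylchroman-4-one | CC(C)=CCc1c(O)c(CC=C(C)C)c2c(c1O)C(=O)C[C@@H](c1cc(O)cc(O)c1)O2 | target

## Summary

Total steps: 5. Longest linear sequence: 5 (from 1).

Three steps most likely to fail, each with a fallback that changes the approach: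

1. **Step 4** (low conversion or ee on a fully substituted, electron-rich chromone). Fallback: form the C2–O bond instead of the C2–aryl bond. Claisen–Schmidt condensation of 5 with 3,5-bis(methoxymethoxy)benzaldehyde gives the symmetric 2′-hydroxychalcone; close it by an enantioselective intramolecular oxa-Michael addition with a bifunctional cinchona-thiourea catalyst, then deprotect.
2. **Step 1** (over- and under-prenylation, gem-diprenyl dearomatised by-products). Fallback: replace phenolate alkylation with cross-coupling. Convert 1 to its 4,6-bis-MOM ether, diiodinate C3/C5 with NIS, and run a double Pd-catalysed Suzuki–Miyaura coupling with prenylboronic acid pinacol ester (linear-selective ligand) to reach 5.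
3. **Step 5** (acid-induced cyclisation of a prenyl group onto a neighbouring phenol to give a dimethylchroman, or incomplete TBS cleavage). Fallback: change the protecting-group plan so no protic acid is needed. Protect 3 as silyl ethers (TBSOTf or TESCl) instead of MOM and finish with a single buffered fluoride desilylation (HF·pyridine or TBAF/AcOH, 0 °C).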